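Subtract the impurity charged from the free catalyst charged before reading any curve.

| flask | substrate | reagent | free catalyst | impurity | temperature | remark | time |
|---|---|---|---|---|---|---|---|
| amber | 0.10 M | 0.20 M | 15 mM | 15 mM | 25 °C | the very flask that is asked about, followed so far |  |
| green | 0.10 M | 0.20 M | 30 mM | 15 mM | 31 °C | run made earlier |  |
| flask | 0.10 M | 0.200 M | 15 mM | 15 mM | 25 °C |  | 10 h |

| run | time / min | target / % | substrate / % |
|---|---|---|---|
| amber | 30.0 | 3.0 | 83.3 |
| amber | 50.0 | 4.1 | 77.4 |
| amber | 80.0 | 4.6 | 66.9 |
| amber | 120 | 6.9 | 61.7 |
| amber | 240 | 7.6 | 54.2 |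
| amber | 360 | 8.5 | 52.8 |
| green | 1.33 | 1.0 | 94.5 |
| green | 4.00 | 0 | 90.4 |
| green | 8.00 | 1.6 | 84.2 |
| green | 12.0 | 0.4 | 75.8 |
| green | 15.0 | 3.0 | 73.8 |
| green | 20.0 | 5.0 | 69.9 |

(scatter of a reading: 1 percentage point)

- north-east: at 10 h take out 90% of the target then present, then wait 20 h
- east: at 10 h add reagent, 100% of the amount charged, then wait 20 h
- south-east: change nothing and wait 20 h more
- north: at 10 h add free catalyst, 50.0% of the amount charged, then wait 20 h
- north-west: at 10 h raise the temperature by 25 K, then wait 20 h

- target, in percent of the substrate first charged, at 10 h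
- the option that brings most further target ("none" if no option brings more than 2 percentage points) (north-east / east / south-east / north / north-west / none)
- target present, with what was taken out counted in, in percent of the substrate first charged, after north-east
- target present, with what was taken out counted in, in percent of the substrate first charged, after south-east

- removed target is counted in
- reactions considered so far: catalyst intermediate D <-> free catalyst + target; reagent + catalyst intermediate A <-> catalyst intermediate B; substrate + free catalyst -> catalyst intermediate A; substrate <-> dormant form; catalyst intermediate C <-> by-product + catalyst intermediate D; free catalyst + impurity -> spent catalyst; catalyst intermediate B <-> catalyst intermediate C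
- additions bring no volume worth counting

In amber that subtraction gave 0 mM, and in green 15.0 mM. I named this difference the catalyst surplus: free catalyst charged minus impurity charged. The impurity acts as a stoichiometric poison, since each event in the listed reaction removes one catalyst and one impurity, so I expected the surplus to hold throughout a run, with every live catalyst form counted. Amber's readings fitted a catalyst dying early: target stood at 8.5% after 360 min, which is 8.50 mM, less than the catalyst charged.

I reckoned the target in amber at 10 h in two ways. A straight line through the last two readings gave 10.3%. At zero surplus, however, live catalyst and impurity fall together as a second-order pair, so late in the run live catalyst goes as the inverse of time and, with substrate about steady (amber read 54.2% and 52.8% at its last two times), target grows with the logarithm of time. That law, through the readings at 120 min and 360 min, gave 9.24%.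

The two parted by 1.1 percentage points, and I took the line to be the one that cheats. It assumes steady live catalyst, and its slope rests on a step of 0.9 points, smaller than the 1.4 points scatter of a difference, which is then stretched to twice its span.

So I committed to the logarithm. Waiting 20 h more gave me 10.8%, a gain of 1.6 points, below the margin. North raised the surplus to 7.50 mM, while the other options left it at 0 mM, so I chose north.

The forecast gave 9.3% now, 10.5% after north-east and 10.2% after south-east, a lower waiting figure than mine, and chose north, on the ground that “fresh catalyst survives”.

    catalyst intermediate D ⇌ free catalyst + target (K = 0.0740 M, k = 0.00380 s⁻¹, Ea = 93.0 kJ mol⁻¹, ΔH = −26.0 kJ mol⁻¹)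
    reagent + catalyst intermediate A ⇌ catalyst intermediate B (K = 2.25 M⁻¹, k = 0.0282 M⁻¹ s⁻¹, Ea = 42.0 kJ mol⁻¹, ΔH = 2.00 kJ mol⁻¹)
    substrate + free catalyst → catalyst intermediate A (k = 0.00726 M⁻¹ s⁻¹, Ea = 70.0 kJ mol⁻¹)
    substrate ⇌ dormant form (K = 0.770, k = 8.84 × 10⁻⁵ s⁻¹, Ea = 99.0 kJ mol⁻¹, ΔH = −2.00 kJ mol⁻¹)
    catalyst intermediate C ⇌ by-product + catalyst intermediate D (K = 0.0722 M, k = 0.00496 s⁻¹, Ea = 79.0 kJ mol⁻¹, ΔH = −20.0 kJ mol⁻¹)
    free catalyst + impurity → spent catalyst (k = 0.196 M⁻¹ s⁻¹, Ea = 40.0 kJ mol⁻¹)
    catalyst intermediate B ⇌ catalyst intermediate C (K = 0.510, k = 0.262 s⁻¹, Ea = 76.0 kJ mol⁻¹, ΔH = −53.0 kJ mol⁻¹)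
    (constants at 25 °C)

The amber flask gave 10.1% at 10 h, 12.4% after north-east and 12.2% after south-east. North brought 35 points, more than any other option. At 600 min the amber flask's free catalyst and catalyst intermediates A, B, C and D summed to 2.09% of the catalyst charged, against 2.1% of the equal impurity charge. A neighbouring flask charged with 9.00 mM of free catalyst had a surplus of −6.00 mM, which reckoned 40.0% of the impurity left over. At 600 min it held 40% of its impurity, free catalyst at 0%, and target at 3.02%.

(All runs are calculated for an exercise.)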